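The route cuts the C1–C5 bond of the spirocycle and rejoins C1 to C10, which turns the spiro[4.5]decane into an angular-methyl decalin dienone. The feature exploited is in the cyclopentane ring. The lactone oxygen (on C3) and the lactone side chain (on C2) sit on adjacent carbons, each one CH2 from spiro carbon C5. This is the imprint of a 2-substituted cyclopent-2-enone spiro-linked at C4. Irradiation in aqueous acid performs three things in one operation: ring-A contraction, transfer of the C10 configuration to C5, and hydration of C10, the handle for the ring-B alkene. Precursor 19 is a 2-(methoxycarbonylmethyl)-1,4-dien-3-one with 6α-methyl and a disiloxane-bridged 7β,8α-diol.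

Key step: step 12

Locants: steroid-type decalin numbering. Ring A = C1, C2, C3, C4, C5, C10; ring B = C5 to C10; the angular methyl is on C10. Every atom keeps its locant after step 12, where C5 becomes the spiro carbon. C11/C12 are the acetate carbons and C13 is the exocyclic methylene. β is the face of ring B that carries the angular methyl in 7–19; α is the other face.

Design remark 1: C10 is built first, on a ring without oxygen, and its axial methyl then steers both ring-B oxygens. Annulating a pre-oxygenated 2,6-dimethylcyclohexanone would place the incoming chain axial (the C10 epimer) and would expose a β-silyloxy ketone to base.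

Design remark 2: the diol is bridged by a tetraisopropyldisiloxane (TIPDS). The bridge tolerates aqueous acetic acid. It also holds both C–O bonds equatorial, in the nodal plane of the dienone, so vinylogous loss of O7 through C6 enolisation is blocked.

Assumption: the C10 carbinol of 20 is drawn with OH anti to the migrated C1 (backside capture of water, axial OH). This centre is erased in step 15.

Step 1
Reactants: 1 (+)-dihydrocarvone; 2 (S)-1-phenylethylamine
Product: 3 (S)-phenylethyl imine of dihydrocarvone
Conditions: TsOH·H2O (cat.), PhMe, reflux, Dean–Stark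
Reagents that add atoms: (S)-1-phenylethylamine, C[C@H](N)c1ccccc1
Why: Acid-catalysed imine condensation driven by azeotropic removal of water; the methyl-bearing α-carbon stays configurationally labile through imine–enamine tautomerism, so both C2 epimers of commercial 1 feed the same enamine in step 2.

Step 2
Reactants: 3 (S)-phenylethyl imine of dihydrocarvone; 4 ethyl vinyl ketone
Product: 6 diketone (2R,5R)-2-methyl-2-(3-oxopentyl)-5-(prop-1-en-2-yl)cyclohexan-1-one, via adduct imine 5 (not isolated)
Conditions: 4, THF, 40 °C; then 10% aq AcOH, rt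
Reagents that add atoms: ethyl vinyl ketone, CCC(=O)C=C; water, O
Why: Chiral-imine Michael addition through the more substituted secondary enamine, in which the enone is taken up in a compact aza-ene-like transition state on the face left open by the (S)-phenylethyl group, a face that coincides with the ring's own preference for axial attack cis to the equatorial isopropenyl group, so quaternary C10 is set by matched double control before mild acid hydrolyses the imine and returns the amine.

Step 3
Reactants: 6 diketone
Product: 7 (−)-10-epi-α-cyperone (4aR,7R)-1,4a-dimethyl-7-(prop-1-en-2-yl)-4,4a,5,6,7,8-hexahydronaphthalen-2(3H)-one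
Conditions: NaOMe, MeOH, rt → 60 °C
Reagents that add atoms: none
Why: Intramolecular aldol condensation (closing half of a Robinson annulation) in which only the CH2 of the ethyl ketone (C6) can reach C5 through a six-membered ring, no stereocentre is formed, and any minor C10 isomer is a diastereomer (chiral-pool centre at C3) that chromatography can remove.

Step 4
Reactants: 7 (−)-10-epi-α-cyperone
Product: 10 enedione (4aR)-1,4a-dimethyl-4,4a,5,6-tetrahydronaphthalene-2,7(3H,8H)-dione, via methoxy hydroperoxide 8 (not isolated), via TEMPO ether 9 (not isolated)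
Conditions: O3, MeOH, −78 °C; FeSO4·7H2O, TEMPO, −78 °C → rt; then mCPBA, CH2Cl2, 0 °C
Reagents that add atoms: TEMPO, CC1(C)CCCC(C)(C)N1[O]
Why: Oxodealkenylation, in which ozone attacks only the electron-rich 1,1-disubstituted alkene and not the conjugated one, divalent iron reduces the α-methoxy hydroperoxide to an alkoxy radical whose β-scission expels methyl acetate, TEMPO traps the C3 radical, and the peracid converts the alkoxyamine into the C3 ketone, erasing the spent C3 stereocentre.

Step 5
Reactants: 10 enedione
Product: 11 ketal enone 3,3-ethylenedioxy-6,10β-dimethyldecal-5-en-7-one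
Conditions: Me3SiOCH2CH2OSiMe3, Me3SiOTf (cat.), CH2Cl2, −78 °C
Reagents that add atoms: 1,2-bis(trimethylsiloxy)ethane, C[Si](C)(C)OCCO[Si](C)(C)C
Why: Noyori ketalisation under kinetic control, where the saturated C3 ketone reacts far faster than the conjugated, tetrasubstituted C7 enone and the aprotic cold medium leaves the C5=C6 bond where it is.

Step 6
Reactants: 11 ketal enone
Product: 12 8α-hydroxy enone
Conditions: KN(SiMe3)2, THF, −78 °C; 2-(phenylsulfonyl)-3-phenyloxaziridine; AcOH quench
Reagents that add atoms: 2-(phenylsulfonyl)-3-phenyloxaziridine, O=S(=O)(c1ccccc1)N1OC1c1ccccc1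
Why: Davis oxidation of the kinetic α′ (C8) enolate, with the oxaziridine approaching anti to the axial angular methyl that is 1,3-related to C8, which gives the equatorial 8α-hydroxyl, also the thermodynamic epimer of this enolisable ketol.

Step 7
Reactants: 12 8α-hydroxy enone
Product: 13 allylic 7β,8α-diol
Conditions: NaBH4, CeCl3·7H2O, MeOH, −78 → −20 °C
Reagents that add atoms: none
Why: Luche 1,2-reduction in which hydride adds axially from the α face, opposite the angular methyl as in 4-en-3-one steroids, so the new C7 hydroxyl is equatorial (β) and trans to O8.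

Step 8
Reactants: 13 allylic 7β,8α-diol
Product: 14 7β,8α-O-TIPDS ketal
Conditions: TIPDSCl2 (1,3-dichloro-1,1,3,3-tetraisopropyldisiloxane), imidazole, DMF, 0 °C → rt
Reagents that add atoms: TIPDSCl2, CC(C)[Si](Cl)(C(C)C)O[Si](Cl)(C(C)C)C(C)C
Why: Double O-silylation in which the reagent first caps the less hindered O8 and then closes a seven-membered ring on O7, a bridge that fits a trans-diequatorial diol and freezes that arrangement without touching a stereocentre.

Step 9
Reactants: 14 7β,8α-O-TIPDS ketal
Product: 16 conjugated enone 6α,10β-dimethyl-7β,8α-(TIPDS-dioxy)decal-4-en-3-one, via deconjugated enone 15 (not isolated)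
Conditions: TsOH·H2O (cat.), THF–H2O, 40 °C
Reagents that add atoms: water, O
Why: Acid hydrolysis of the dioxolane followed by β,γ to α,β enone isomerisation through the 3,5-dienol, where C6 is protonated under equilibrating conditions and settles with its methyl equatorial (α) as in 6-methyl-4-en-3-one steroids, while the locked equatorial C7–O bond is orthogonal to the dienol π system and should not be expelled.

Step 10
Reactants: 16 conjugated enone; 17 methyl bromoacetate
Product: 18 2-(methoxycarbonylmethyl) enone (C2 epimers)
Conditions: LiN(i-Pr)2, THF, −78 °C; 17, DMPU, −78 → −30 °C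
Reagents that add atoms: methyl bromoacetate, COC(=O)CBr
Why: Kinetic α′-enolate alkylation (SN2) at C2 of the 4-en-3-one, leaving the γ-hydrogen at C6 untouched, with the C2 configuration irrelevant because this carbon becomes sp2 in step 11.

Step 11
Reactants: 18 2-(methoxycarbonylmethyl) enone
Product: 19 cross-conjugated dienone 2-(methoxycarbonylmethyl)-6α,10β-dimethyl-7β,8α-(TIPDS-dioxy)decala-1,4-dien-3-one
Conditions: DDQ, 1,4-dioxane, reflux
Reagents that add atoms: none
Why: DDQ dehydrogenation through the 2,4-dienol and hydride loss from C1, the standard 4-en-3-one to 1,4-dien-3-one conversion that also serves 2-alkyl substrates, run without added acid so that the 3,5-dienol pathway to a 4,6-dienone stays closed.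

Step 12
Reactants: 19 cross-conjugated dienone
Product: 20 spiro carbinol: 2-(methoxycarbonylmethyl)cyclopent-2-enone spiro-fused at C5 with C1 α and C4 β; 10β-OH 10α-CH3; 6α-CH3; 7β,8α-O-TIPDS
Conditions: hν (450 W medium-pressure Hg lamp, Pyrex), AcOH–H2O–1,4-dioxane 5:3:2, about 5 mM, N2-sparged, 15 °C, stopped at full conversion
Reagents that add atoms: water, O
Why: Excitation (n→π*) and intersystem crossing let the two β-carbons C1 and C5 bond across ring A, electron demotion gives the bicyclo[3.1.0] oxyallyl zwitterion (cyclopropane C1–C5–C10), acetic acid protonates its oxygen before it can slide to the lumiketone, and the hydroxyallyl cation is discharged by scission of C1–C10 as water binds C10. This is the type A cross-conjugated cyclohexadienone photorearrangement in its aqueous-acid variant, long used to turn 2-alkyl 6/6-fused dienones into spiro[4.5]decenone carbinols. The cyclopentenone ring (C1–C2–C3–C4–C5) closes by transannular C1–C5 bonding inside ring A followed by release of C10, a net 1,2-shift of C1 from C10 to C5 and not an exo or endo attack of a chain. Spiro C5 is controlled by the C10 stereocentre, because C1 stays on the α face of ring B on which it was attached, and the C10 carbinol is controlled by backside entry of water anti to the departing C1, which makes the hydroxyl axial. The step needs C1–C10 and not C5–C10 cleavage (spiro ketone against hydroazulenone), and the substrate secures this with an alkyl group on C2 and only hydrogen on C4, so that the cationic charge sits on C2 next to C1. The Pyrex filter and the early stop protect the weakly absorbing cyclopentenone, and the acid-stable, equatorially locked disiloxane keeps O7 and O8 out of play.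

Step 13
Reactants: 20 spiro carbinol
Product: 22 unsaturated lactone (C1=C2; O3 on the C10 side), via hydroxy ester 21 (not isolated)
Conditions: (S)-Me-CBS [(S)-1-methyl-3,3-diphenyltetrahydro-1H,3H-pyrrolo[1,2-c][1,3,2]oxazaborole] (0.3 equiv), catecholborane, PhMe, −78 °C; aqueous work-up; then PPTS (cat.), PhMe, 50 °C
Reagents that add atoms: none
Why: Corey–Bakshi–Shibata reduction then acid-catalysed lactonisation, where ring B shows the flat cyclopentenone two nearly mirror-like flanks (C6–CH3 against C10–CH3) so the catalyst decides, the α-branched alkenyl arm C2 acts as the large group, and the (S)-oxazaborolidine delivers hydride from the C6 side to give the (3R)-alcohol with oxygen on the C10 side, which then displaces methanol from the ester.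

Step 14
Reactants: 22 unsaturated lactone
Product: 23 saturated cis-fused hydroxy lactone (H2 and H3 on the C6 side)
Conditions: H2 (4 atm), 5% Rh/Al2O3, EtOAc, rt
Reagents that add atoms: none
Why: Heterogeneous syn hydrogenation in which the lactone ring folds toward the C10 side, the alkene therefore meets the surface by the face that carries H3, and only the cis-fused bicyclo[3.3.0] lactone is accessible, which fixes C2, with Rh chosen to suppress allylic C3–O hydrogenolysis and no other alkene yet present.

Step 15
Reactants: 23 saturated cis-fused hydroxy lactone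
Product: 24 ring-B alkene lactone (C9=C10 with 10-CH3)
Conditions: SOCl2, pyridine, −10 °C
Reagents that add atoms: none
Why: E2 dehydration through the chlorosulfite, where the axial C10–O bond is antiperiplanar to the axial hydrogen on C9 and C5 carries no hydrogen, so the trisubstituted C9=C10 alkene is expected ahead of the exocyclic isomer.

Step 16
Reactants: 24 ring-B alkene lactone; 25 Eschenmoser's salt
Product: 28 α-methylene lactone, via Mannich base 26 (not isolated), via methiodide 27 (not isolated)
Conditions: LiN(i-Pr)2, THF, −78 °C; 25, → rt; MeI; then aq NaHCO3, CH2Cl2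
Reagents that add atoms: Eschenmoser's salt (N,N-dimethylmethyleneiminium iodide), C=[N+](C)C.[I-]
Why: Mannich reaction of the lactone enolate, N-methylation and Hofmann-type β-elimination, a standard α-methylenation in which C11 ends sp2 so no stereocentre arises and the non-enolisable centres C2 and C3 are safe.

Step 17
Reactants: 28 α-methylene lactone
Product: 29 primary allylic alcohol (10-CH2OH)
Conditions: SeO2 (0.5 equiv), t-BuOOH, CH2Cl2, rt
Reagents that add atoms: selenium dioxide, O=[Se]=O; tert-butyl hydroperoxide, CC(C)(C)OO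
Why: Riley allylic oxidation (ene reaction then [2,3]-shift) in which selenium binds C9 and oxygen is returned to an allylic carbon on the more substituted terminus C10, where the methyl is the only candidate because C5 is quaternary, while the electron-poor methylene lactone is inert to the electrophilic ene step.

Step 18
Reactants: 29 primary allylic alcohol; 30 angelic acid
Product: 32 TIPDS-protected angelate, via mixed anhydride 31 (not isolated)
Conditions: 30, 2,4,6-Cl3C6H2COCl, Et3N, PhMe, rt; then 29, 75 °C
Reagents that add atoms: angelic acid, C/C=C(/C)C(=O)O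
Why: Yamaguchi-type mixed-anhydride esterification run without DMAP, so that no reversible conjugate addition can turn the (Z)-angelate into the tiglate, the unhindered primary alcohol attacking the less shielded angeloyl carbonyl.

Step 19
Reactants: 32 TIPDS-protected angelate
Product: 33 CNP0224912.1
Conditions: Et3N·3HF, THF, rt
Reagents that add atoms: none
Why: Fluoride-induced Si–O cleavage in a buffered, weakly acidic medium that leaves the angelate, the allylic ester and the Michael-acceptor lactone alone and touches no stereocentre.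

Compound list

1 | (+)-dihydrocarvone, (5R)-2-methyl-5-(prop-1-en-2-yl)cyclohexan-1-one, commercial C2 epimer mixture | CC1CC[C@H](CC1=O)C(C)=C | starting material
2 | (S)-(−)-1-phenylethylamine | C[C@H](N)c1ccccc1 | starting material
3 | (S)-phenylethyl imine of 1 | CC1CC[C@H](CC1=N[C@@H](C)c1ccccc1)C(C)=C | intermediate
4 | ethyl vinyl ketone (pent-1-en-3-one) | CCC(=O)C=C | starting material
5 | adduct imine, quaternary carbon set | CCC(=O)CC[C@@]1(C)CC[C@H](CC1=N[C@@H](C)c1ccccc1)C(C)=C | intermediate
6 | (2R,5R)-2-methyl-2-(3-oxopentyl)-5-(prop-1-en-2-yl)cyclohexan-1-one | CCC(=O)CC[C@@]1(C)CC[C@H](CC1=O)C(C)=C | intermediate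
7 | (−)-10-epi-α-cyperone, (4aR,7R) | O=C1CC[C@@]2(C)CC[C@H](CC2=C1C)C(C)=C | intermediate
8 | α-methoxy hydroperoxide from the isopropenyl group of 7 | O=C1CC[C@@]2(C)CC[C@H](CC2=C1C)C(C)(OC)OO | intermediate
9 | C3 TEMPO ether (C3 epimers) | O=C1CC[C@@]2(C)CCC(CC2=C1C)ON3C(C)(C)CCCC3(C)C | intermediate
10 | (4aR)-1,4a-dimethyl-4,4a,5,6-tetrahydronaphthalene-2,7(3H,8H)-dione (5-ene-3,7-dione) | O=C1CC[C@@]2(C)CCC(=O)CC2=C1C | intermediate
11 | 3,3-ethylenedioxy-6,10β-dimethyldecal-5-en-7-one | O=C1CC[C@@]2(C)CCC3(OCCO3)CC2=C1C | intermediate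
12 | 8α-hydroxy derivative of 11 | O=C1[C@@H](O)C[C@@]2(C)CCC3(OCCO3)CC2=C1C | intermediate
13 | 7β,8α-diol (5-ene, 3-ketal) | O[C@@H]1[C@@H](O)C[C@@]2(C)CCC3(OCCO3)CC2=C1C | intermediate
14 | 7β,8α-O-TIPDS derivative of 13 | CC1=C2CC3(OCCO3)CC[C@]2(C)C[C@@H]4O[Si](C(C)C)(C(C)C)O[Si](C(C)C)(C(C)C)O[C@@H]14 | intermediate
15 | deconjugated 5-en-3-one | CC1=C2CC(=O)CC[C@]2(C)C[C@@H]3O[Si](C(C)C)(C(C)C)O[Si](C(C)C)(C(C)C)O[C@@H]13 | intermediate
16 | 6α,10β-dimethyl-7β,8α-(TIPDS-dioxy)decal-4-en-3-one | O=C1CC[C@]2(C)C[C@@H]3O[Si](C(C)C)(C(C)C)O[Si](C(C)C)(C(C)C)O[C@H]3[C@H](C)C2=C1 | intermediate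
17 | methyl bromoacetate | COC(=O)CBr | starting material
18 | 2-(methoxycarbonylmethyl) derivative of 16 (C2 epimers) | COC(=O)CC1C[C@]2(C)C[C@@H]3O[Si](C(C)C)(C(C)C)O[Si](C(C)C)(C(C)C)O[C@H]3[C@H](C)C2=CC1=O | intermediate
19 | key-step precursor, 2-(methoxycarbonylmethyl)-1,4-dien-3-one, 6α-CH3, 10β-CH3, 7β,8α-O-TIPDS | COC(=O)CC1=C[C@]2(C)C[C@@H]3O[Si](C(C)C)(C(C)C)O[Si](C(C)C)(C(C)C)O[C@H]3[C@H](C)C2=CC1=O | intermediate
20 | key-step product, spiro[4.5]decenone carbinol, C1 α and C4 β at C5, 10β-OH (axial) | COC(=O)CC1=C[C@]2(CC1=O)[C@@](C)(O)C[C@@H]3O[Si](C(C)C)(C(C)C)O[Si](C(C)C)(C(C)C)O[C@H]3[C@@H]2C | intermediate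
21 | (3R)-allylic alcohol, hydroxy ester | COC(=O)CC1=C[C@]2(C[C@H]1O)[C@@](C)(O)C[C@@H]3O[Si](C(C)C)(C(C)C)O[Si](C(C)C)(C(C)C)O[C@H]3[C@@H]2C | intermediate
22 | β,γ-unsaturated γ-lactone (C1=C2) | O=C1CC2=C[C@]3(C[C@H]2O1)[C@@](C)(O)C[C@@H]4O[Si](C(C)C)(C(C)C)O[Si](C(C)C)(C(C)C)O[C@H]4[C@@H]3C | intermediate
23 | saturated cis-fused lactone, 10-carbinol retained | O=C1C[C@H]2C[C@]3(C[C@H]2O1)[C@@](C)(O)C[C@@H]4O[Si](C(C)C)(C(C)C)O[Si](C(C)C)(C(C)C)O[C@H]4[C@@H]3C | intermediate
24 | C9=C10 alkene lactone | O=C1C[C@H]2C[C@]3(C[C@H]2O1)C(C)=C[C@@H]4O[Si](C(C)C)(C(C)C)O[Si](C(C)C)(C(C)C)O[C@H]4[C@@H]3C | intermediate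
25 | Eschenmoser's salt | C=[N+](C)C.[I-] | starting material
26 | α-(dimethylaminomethyl) lactone (C11 epimers) | CN(C)CC1C(=O)O[C@@H]2C[C@@]3(C[C@H]12)C(C)=C[C@@H]4O[Si](C(C)C)(C(C)C)O[Si](C(C)C)(C(C)C)O[C@H]4[C@@H]3C | intermediate
27 | methiodide of 26 | C[N+](C)(C)CC1C(=O)O[C@@H]2C[C@@]3(C[C@H]12)C(C)=C[C@@H]4O[Si](C(C)C)(C(C)C)O[Si](C(C)C)(C(C)C)O[C@H]4[C@@H]3C.[I-] | intermediate
28 | α-methylene lactone | C=C1C(=O)O[C@@H]2C[C@@]3(C[C@H]12)C(C)=C[C@@H]4O[Si](C(C)C)(C(C)C)O[Si](C(C)C)(C(C)C)O[C@H]4[C@@H]3C | intermediate
29 | 10-hydroxymethyl compound | C=C1C(=O)O[C@@H]2C[C@@]3(C[C@H]12)C(CO)=C[C@@H]4O[Si](C(C)C)(C(C)C)O[Si](C(C)C)(C(C)C)O[C@H]4[C@@H]3C | intermediate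
30 | angelic acid, (Z)-2-methylbut-2-enoic acid | C/C=C(/C)C(=O)O | starting material
31 | angelic 2,4,6-trichlorobenzoic anhydride | C/C=C(/C)C(=O)OC(=O)c1c(Cl)cc(Cl)cc1Cl | intermediate
32 | TIPDS-protected angelate | C=C1C(=O)O[C@@H]2C[C@@]3(C[C@H]12)C(COC(=O)/C(C)=C\C)=C[C@@H]4O[Si](C(C)C)(C(C)C)O[Si](C(C)C)(C(C)C)O[C@H]4[C@@H]3C | intermediate
33 | CNP0224912.1 (2R,3R,5R,6R,7S,8S in route locants) | C=C1C(=O)O[C@@H]2C[C@@]3(C[C@H]12)C(COC(=O)/C(C)=C\C)=C[C@H](O)[C@@H](O)[C@@H]3C | target

Total step count: 19. Longest linear sequence: 19 steps (1 to 33).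

Steps most likely to fail

Step 12. The greasy disiloxane may not stay dissolved in the aqueous acid. That lengthens irradiation, lets product 20 absorb and be photolysed further, and gives the zwitterion time to leak toward the lumiketone or toward C5–C10 cleavage. The fallback runs the key step without the protecting group. Starting from 19, the bridge is removed with Et3N·3HF to give dienone diol F1. This diol dissolves in plain 45% aqueous AcOH and is irradiated there through Pyrex to give spiro triol F2. TIPDSCl2 and imidazole then re-bridge only the vicinal secondary diol, since the tertiary carbinol does not silylate, and the route is rejoined at 20.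

Step 14. Uptake at the neopentyl trisubstituted alkene may be slow, with allylic C3–O hydrogenolysis or erosion of facial selectivity. The fallback uses hydroxyl-directed delivery followed by inversion. Starting from 20, (R)-Me-CBS and catecholborane give the 3-epimeric allylic alcohol F3, which is kept as the hydroxy ester with no acid treatment. [Ir(cod)(PCy3)(py)]PF6 and H2 in CH2Cl2 deliver hydrogen from the hydroxyl-bearing C6 side to give trans hydroxy ester F4, which already has the correct C2. LiOH at 0 °C gives hydroxy acid F5. Mitsunobu lactonisation (PPh3, DIAD) then closes the cis-lactone with inversion at C3, rejoining at 23.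

Step 17. The ene step at hindered C9, next to the silyloxy carbon, may be sluggish, and over-oxidation may give the enal, whose reduction would endanger the methylene lactone. The fallback is an epoxide route that needs neither selenium nor the regiocontrol of step 15.
- Starting from 23, Burgess reagent gives exocyclic alkene F6. The elimination is syn, and the axial sulfamate finds a syn-periplanar hydrogen only on the methyl group.
- mCPBA gives spiro-epoxide F7.
- Cp2TiCl2 and Mn (trivalent titanium) open the epoxide to the tertiary C10 radical. Hydrogen loss from C9, the only ring β-carbon that carries hydrogen, gives primary allylic alcohol F8.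
- The sequence of step 16 with one extra equivalent of LiN(i-Pr)2 proceeds through Mannich base F9 and methiodide F10 and rejoins at 29.

Further compounds

F1 | step 12 | dienone diol (19 without the disiloxane) | COC(=O)CC1=C[C@]2(C)C[C@H](O)[C@@H](O)[C@H](C)C2=CC1=O
F2 | step 12 | spiro triol (20 without the disiloxane) | COC(=O)CC1=C[C@]2(CC1=O)[C@@](C)(O)C[C@H](O)[C@@H](O)[C@@H]2C
F3 | step 14 | 3-epimeric allylic alcohol (OH on the C6 side) | COC(=O)CC1=C[C@]2(C[C@@H]1O)[C@@](C)(O)C[C@@H]3O[Si](C(C)C)(C(C)C)O[Si](C(C)C)(C(C)C)O[C@H]3[C@@H]2C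
F4 | step 14 | trans hydroxy ester | COC(=O)C[C@H]1C[C@]2(C[C@@H]1O)[C@@](C)(O)C[C@@H]3O[Si](C(C)C)(C(C)C)O[Si](C(C)C)(C(C)C)O[C@H]3[C@@H]2C
F5 | step 14 | trans hydroxy acid | OC(=O)C[C@H]1C[C@]2(C[C@@H]1O)[C@@](C)(O)C[C@@H]3O[Si](C(C)C)(C(C)C)O[Si](C(C)C)(C(C)C)O[C@H]3[C@@H]2C
F6 | step 17 | exocyclic alkene lactone | O=C1C[C@H]2C[C@]3(C[C@H]2O1)C(=C)C[C@@H]4O[Si](C(C)C)(C(C)C)O[Si](C(C)C)(C(C)C)O[C@H]4[C@@H]3C
F7 | step 17 | spiro-epoxide lactone (C10 epimers) | O=C1C[C@H]2C[C@]3(C[C@H]2O1)C5(CO5)C[C@@H]4O[Si](C(C)C)(C(C)C)O[Si](C(C)C)(C(C)C)O[C@H]4[C@@H]3C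
F8 | step 17 | 10-hydroxymethyl C9=C10 lactone | O=C1C[C@H]2C[C@]3(C[C@H]2O1)C(CO)=C[C@@H]4O[Si](C(C)C)(C(C)C)O[Si](C(C)C)(C(C)C)O[C@H]4[C@@H]3C
F9 | step 17 | Mannich base of F8 | CN(C)CC1C(=O)O[C@@H]2C[C@@]3(C[C@H]12)C(CO)=C[C@@H]4O[Si](C(C)C)(C(C)C)O[Si](C(C)C)(C(C)C)O[C@H]4[C@@H]3C
F10 | step 17 | methiodide of F9 | C[N+](C)(C)CC1C(=O)O[C@@H]2C[C@@]3(C[C@H]12)C(CO)=C[C@@H]4O[Si](C(C)C)(C(C)C)O[Si](C(C)C)(C(C)C)O[C@H]4[C@@H]3C.[I-]
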